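The left-handed product is what is counted here, and the questions compare its rate at one conversion, called the mark, and not at one time.

common to all: left-handed substrate 0.080 M; right-handed substrate 0.080 M; free catalyst 40 µM

| run | partner | remark |
|---|---|---|
| dusk | 0.088 M | the very flask that is asked about, followed so far |
| flask | 0.0880 M |  |

dusk run (percent of the left-handed substrate and right-handed substrate together charged)

| time / min | left-handed product / % | left-handed substrate / % |
|---|---|---|
| 0.333 | 3.4 | 46.7 |
| 1.00 | 8.4 | 42.0 |
| 2.00 | 13.9 | 37.6 |
| 2.50 | 14.9 | 35.4 |
| 4.00 | 21.0 | 30.0 |
| 5.00 | 21.3 | 27.7 |

(standard deviation of a reading: 0.5 percentage points)

- free catalyst is single-handed; left-handed substrate and right-handed substrate are mirror images of each other, charged as a racemate, each of them at the stated concentration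
- no earlier run changes the charge of free catalyst; that part of a forecast is a guess
- no earlier run changes the charge of partner; that part of a forecast is a guess

1. factor on the rate of making left-handed product when 10 % of the left-handed substrate and right-handed substrate together are converted if partner is charged twice over
2. factor on the rate when 10 % of the left-handed substrate and right-handed substrate together are converted if free catalyst is charged at 200 µM instead

The flask can be built up one process at a time. First comes the main step alone: partner, left-handed substrate and free catalyst make left-handed product, one partner taken per product, with the rate taken as first order in each.

Next comes the right-handed substrate, assumed to take partner in the same way. The symmetric case serves as the zero of the scale. With no preference between the hands, left-handed product stands at 5.00 % at the mark, and with full preference at 10 %. The dusk run shows 3.4 % at 0.333 min, which is less than the first, and 13.9 % at 2.00 min, which is more than the second, so the mark lies between those readings. The split leaves the partner count as it is: conversion is reckoned over both substrates together. One partner per converted substrate leaves 0.0720 M at the mark, the mark partner. With the charge doubled, the mark partner is 0.160 M, so the factor is 2.22, not the plain doubling of the charge. For free catalyst the mark partner stays the same, and the factor is the charge ratio, 5.00.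

Last comes the rest. The left-handed first-order constant read from the dusk run falls from 0.159 /min early to 0.0798 /min late, and no earlier run changes the charge of partner or of free catalyst. If free catalyst is lost with time, both factors stand above these values, since a rate raised by either change brings the mark sooner. On that assumption, the reckoning here commits to slightly above 2.22 and 5.00.

The forecast gives 1.9 for partner and 4.6 for free catalyst, each lower than this reckoning; of the partner factor it says “I shade this down for possible saturation”.

The flask gives factors of 2.37 for partner and 5.49 for free catalyst.

    partner + free catalyst + left-handed substrate → free catalyst + left-handed product (k = 1000 /M²/s)
    partner + free catalyst + right-handed substrate → free catalyst + right-handed product (k = 180 /M²/s)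
    free catalyst → spent catalyst (k = 0.00190 /s)

In this flask the mark comes at 1.02 min, and by 2.50 min free catalyst stands at 75.2 % of its charge, with spent catalyst at 24.8 %. Dividing the partner factor by the ratio of mark partners, 0.160 M over 0.0720 M, leaves 1.07, and dividing the catalyst factor by its charge ratio leaves 1.10.

The earlier runs and the new flask are simulated for substances that don't exist.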